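One percent in these tables is 0.0400 mM of substrate, counted over both mirror images, so each substrate starts at half of the total.

| flask | left-handed substrate | right-handed substrate | protic impurity | solid reagent | catalyst | remark | time |
|---|---|---|---|---|---|---|---|
| north-west | 2 mM | 2 mM | 0.040 mM | 2 mM | 7 µM | the very flask that is asked about, followed so far |  |
| flask | 2.0 mM | 2.0 mM | 0.0400 mM | 2.00 mM | 7.0 µM |  | 10 min |

- north-west (time / s: left-handed substrate / %, right-handed substrate / %): 10.0: 42.4, 47.1; 15.0: 37.7, 44.8; 25.0: 28.7, 40.2; 40.0: 19.7, 34.4; 50.0: 18.9, 33.6

(standard deviation of a reading: 0.5 percentage points)

- catalyst is single-handed; left-handed substrate and right-handed substrate are mirror images of each other, charged as a racemate, each of them at the stated concentration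
- solid reagent is a solid; its amount is given per volume of the solution
- the numbers in the tables scatter by 0.5 percentage points (one standard deviation)
- at the start none of the solid reagent is in solution
- an excess is the difference of the two amounts in percent of their sum
- an excess is below zero if the other one leads

1. part of the left-handed substrate and right-handed substrate charged together that has reacted at 10 min
2. excess of left-handed product over right-handed product in the product at 10 min
3. excess of right-handed substrate over left-handed substrate among what is left of the two at 10 min

The bench rule for a flask fed from a solid is a steady pace, and the north-west run shows one: the reacted part grows from 17.5% at 15.0 s to 31.1% at 25.0 s. Carried on to 10 min, that pace gives an impossible 816%. The border is a ratio of charges. Taking the solid reagent as the limiting reagent, one per substrate and one per protic impurity, the ceiling is 49.0%, which the pace reaches after 36.0 s, far short of the asked time. The run bends there: from 40.0 s to 50.0 s the reacted part gains 1.6 percentage points, reaching 47.5%.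

The split between the mirror images follows from the selectivity factor, the logarithm of the left-handed substrate's remaining fraction divided by that of the right-handed substrate's, 2.45 at the last reading. Put back once, it shares the remaining 1.5 points up to the ceiling in proportion to s[left-handed substrate] against [right-handed substrate]. So eP lies between 30.5% and 30.9%, and eS between 28.0% and 29.3%.

The forecast gives 48.3%, 31.5% and 29.4%, with “the reaction dead long before 10 min”.

The flask gives 46.9%, 30.6% and 27.0%: eP falls inside the reckoned span, while c and eS fall below it.

    partner + catalyst + left-handed substrate → catalyst + left-handed product (k = 2.40 × 10⁷ /M²/s)
    partner + catalyst + right-handed substrate → catalyst + right-handed product (k = 9.97 × 10⁶ /M²/s)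
    partner + protic impurity → quenched reagent (k = 2470 /M/s)
    partner → decomposed reagent (k = 0.0151 /s)
    solid reagent ⇌ partner, rate k5*(cs5 - [partner]) while solid is left; crystals form when [partner] > cs5 (solubility = 0.910 mM, k = 0.0733 /s)

The partner has a half-life of 2.1 s by the left-handed step with charges as given, against 0.77 min by decomposing. Decomposed reagent stands at 0.0851 mM in this flask, 2.13% of the substrates, the distance from 49.0% to 46.9%. Here s turns the 67% of right-handed substrate left into 38.2% of left-handed substrate, against 39% computed. In the neighbour flask with [catalyst] = 0.0018 mM, 72% of right-handed substrate left gives 44.0% by s; the computed value is 45%, at c = 41.9%.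

All runs come from a simulation for an exercise, and the scatter is random.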